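**Retrosynthetic overview**

1. The pyran is opened last at C3=C4 (ring-closing metathesis of a C4a-vinyl group with the vinyl group of an (R)-linalyl ether); the O1–C2 bond and the R centre at C2 come unchanged from (R)-linalool, and the acyl stereocentre comes from (R)-2-methylbutanoic acid (C-acylation at C6).
2. The carbocycle is cut at the ring-fusion bond C4a=C8a. This bond is the enol-ether C=C of a vinylogous ester (C8a carries O1 and the quaternary C8; C4a lies α to the C5 carbonyl), which is the retron of an ester-carbonyl Wittig olefination.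
3. The ring is therefore made in a [3+3] sense: an acyl-ylide anion (C4a–C5–C6) is C-acylated by linalyl dimethylmalonyl chloride (C7–C8–C8a), and the ylide then closes onto the ester carbon that already bears the tertiary alkoxy group.
4. What makes this possible: C8 is quaternary (no α-hydrogen, gem-dialkyl effect, no aromatisation), and the oxygen lost from C8a leaves on phosphorus, so the chiral alkoxy group stays. Ring order: carbocycle (step 3), then pyran (step 7).

Key step: step 3

Assumption: chromene numbering (O1, C2, C3, C4, C4a, C5 to C8, C8a) is used for ring atoms; enolised β-dicarbonyl compounds are drawn as one tautomer; (R)-linalool, dimethylmalonyl dichloride and (R)-2-methylbutanoic acid are taken as purchasable; the C2 centre of the final 2H-pyran is taken as configurationally stable at or below 30 °C, so nothing is heated after step 3.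

**Route**

Step 1
Reactants: 1 (R)-linalool [(3R)-3,7-dimethylocta-1,6-dien-3-ol]; 2 dimethylmalonyl dichloride (2,2-dimethylpropanedioyl dichloride)
Product: 4 (3R)-3,7-dimethylocta-1,6-dien-3-yl 3-chloro-2,2-dimethyl-3-oxopropanoate, via lithium alkoxide 3 (not isolated)
Conditions: n-BuLi (1.0 equiv), THF, −78 °C; cannulated into 2 (3 equiv), THF, −78 to 0 °C; excess 2 removed under vacuum
Reagents that add atoms: none
Why: O-acylation of a tertiary lithium alkoxide by an acid chloride; the excess of the symmetrical dichloride (no α-hydrogen, so no ketene) should favour monoacylation, and no bond to the stereocentre is touched.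

Step 2
Reactants: 5 chloroacetone (1-chloropropan-2-one); 6 tributylphosphine
Product: 7 tributyl(2-oxopropyl)phosphonium chloride
Conditions: THF, 0 to 20 °C
Reagents that add atoms: none
Why: SN2 quaternisation of a trialkylphosphine by an α-chloro ketone should give the acetonylphosphonium salt cleanly.

Step 3
Reactants: 4 (3R)-3,7-dimethylocta-1,6-dien-3-yl 3-chloro-2,2-dimethyl-3-oxopropanoate; 7 tributyl(2-oxopropyl)phosphonium chloride
Product: 10 3-hydroxy-6,6-dimethyl-5-{[(3R)-3,7-dimethylocta-1,6-dien-3-yl]oxy}cyclohexa-2,4-dien-1-one, via ylide anion 8 (not isolated), via diketo ylide 9 (not isolated)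
Conditions: 7 (2.1 equiv), LiN(iPr)2 (4.2 equiv), THF, −78 °C; 4 (1.0 equiv), −78 to 0 °C; AcOH (2.1 equiv); then 60 °C
Reagents that add atoms: none
Why: Proposed new method: the lithium enolate 8 of the acyl ylide is C-acylated at its terminal carbon by the acid chloride of 4 (established reactivity of acyl-ylide anions), and in 9 the ylide carbon adds to the ester carbonyl, the oxaphosphetane then losing Bu3PO to form the C4a=C8a enol-ether bond, so that phosphorus and not the tertiary alkoxide carries off the carbonyl oxygen (a Dieckmann closure at the same carbon would expel the chiral alkoxide). The closest known reactions are intramolecular Wittig olefinations of ester carbonyls by stabilised ylides that give cyclic enol ethers (4-alkoxybutenolides from α-hydroxy esters and Ph3P=C=C=O, chromones and benzofurans from acyloxy-substituted ylides); closure of an acyclic tertiary-alkyl ester to a carbocyclic vinylogous ester has not been shown. The six-membered ring closes by 6-exo-trig attack on the ester C=O. No stereocentre is formed and no bond to the carbinol carbon is made or broken, so the R configuration of 1 is carried through. The step needs C- rather than O-attack of the ambident acyl ylide, olefination rather than loss of the alkoxide, and a temperature below that of the Claisen shift of the tertiary allyl vinyl ether product; the quaternary C8 (no α-hydrogen, gem-dialkyl effect), the more nucleophilic trialkylphosphine ylide (closure expected at 60 °C) and the irreversible loss of Bu3PO should secure this.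

Step 4
Reactants: 10 3-hydroxy-6,6-dimethyl-5-{[(3R)-3,7-dimethylocta-1,6-dien-3-yl]oxy}cyclohexa-2,4-dien-1-one; 11 (R)-2-methylbutanoic acid
Product: 13 3-hydroxy-6,6-dimethyl-2-[(2R)-2-methylbutanoyl]-5-{[(3R)-3,7-dimethylocta-1,6-dien-3-yl]oxy}cyclohexa-2,4-dien-1-one, via enol ester 12 (not isolated)
Conditions: DCC, DMAP, CH2Cl2, 0 to 20 °C
Reagents that add atoms: none
Why: Steglich esterification of the enol followed by DMAP-mediated 1,3 O-to-C acyl shift (the usual route to 2-acylcyclohexane-1,3-diones) should put the acyl group on C6, because the enolate charge lies on that carbon and not on C4a; the α-stereocentre arrives with 11 and is not touched under these conditions.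

Step 5
Reactants: 13 3-hydroxy-6,6-dimethyl-2-[(2R)-2-methylbutanoyl]-5-{[(3R)-3,7-dimethylocta-1,6-dien-3-yl]oxy}cyclohexa-2,4-dien-1-one
Product: 14 3-hydroxy-4-iodo-6,6-dimethyl-2-[(2R)-2-methylbutanoyl]-5-{[(3R)-3,7-dimethylocta-1,6-dien-3-yl]oxy}cyclohexa-2,4-dien-1-one
Conditions: N-iodosuccinimide, CH2Cl2, 0 °C, dark
Reagents that add atoms: N-iodosuccinimide O=C1CCC(=O)N1I
Why: Electrophilic iodination at the only free ring carbon (C4a, the enol-ether α-carbon of the vinylogous ester), as in α-iodination of β-alkoxy enones; the isolated alkenes should react far more slowly with the neutral reagent.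

Step 6
Reactants: 14 3-hydroxy-4-iodo-6,6-dimethyl-2-[(2R)-2-methylbutanoyl]-5-{[(3R)-3,7-dimethylocta-1,6-dien-3-yl]oxy}cyclohexa-2,4-dien-1-one
Product: 15 4-ethenyl-3-hydroxy-6,6-dimethyl-2-[(2R)-2-methylbutanoyl]-5-{[(3R)-3,7-dimethylocta-1,6-dien-3-yl]oxy}cyclohexa-2,4-dien-1-one
Conditions: tributyl(vinyl)stannane, Pd2(dba)3, AsPh3, CuI, DMF, 20 °C
Reagents that add atoms: tributyl(vinyl)stannane CCCC[Sn](CCCC)(CCCC)C=C
Why: Stille coupling of an α-iodo vinylogous ester with a vinylstannane, run at room temperature with the copper co-catalyst so that transmetalation outruns intramolecular carbopalladation and no Claisen shift can set in.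

Step 7
Reactants: 15 4-ethenyl-3-hydroxy-6,6-dimethyl-2-[(2R)-2-methylbutanoyl]-5-{[(3R)-3,7-dimethylocta-1,6-dien-3-yl]oxy}cyclohexa-2,4-dien-1-one
Product: 16 (2R)-5-hydroxy-2,8,8-trimethyl-6-[(2R)-2-methylbutanoyl]-2-(4-methylpent-3-en-1-yl)-2H-chromen-7(8H)-one
Conditions: second-generation Grubbs catalyst (5 mol %), CH2Cl2, 30 °C
Reagents that add atoms: none
Why: Ring-closing metathesis of the two terminal vinyl groups (the known route from 2-vinylaryl 1,1-disubstituted allyl ethers to 2,2-disubstituted 2H-chromenes) should close the six-membered pyran faster than the etherified linalyl unit can cyclise onto its trisubstituted alkene, and since no bond to C2 is broken the R configuration is retained.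

**Compound list**

1 | (R)-linalool, (3R)-3,7-dimethylocta-1,6-dien-3-ol | C=C[C@](C)(O)CCC=C(C)C | starting material
2 | dimethylmalonyl dichloride | CC(C)(C(Cl)=O)C(Cl)=O | starting material
3 | lithium (3R)-3,7-dimethylocta-1,6-dien-3-olate | [Li]O[C@](C)(CCC=C(C)C)C=C | intermediate
4 | (3R)-3,7-dimethylocta-1,6-dien-3-yl 3-chloro-2,2-dimethyl-3-oxopropanoate | ClC(=O)C(C)(C)C(=O)O[C@](C)(CCC=C(C)C)C=C | intermediate
5 | chloroacetone | CC(=O)CCl | starting material
6 | tributylphosphine | CCCCP(CCCC)CCCC | starting material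
7 | tributyl(2-oxopropyl)phosphonium chloride | CCCC[P+](CCCC)(CCCC)CC(C)=O.[Cl-] | intermediate
8 | lithium 3-(tributyl-λ5-phosphanylidene)prop-1-en-2-olate (ylide anion) | [Li]OC(=C)C=P(CCCC)(CCCC)CCCC | intermediate
9 | (3R)-3,7-dimethylocta-1,6-dien-3-yl 2,2-dimethyl-3,5-dioxo-6-(tributyl-λ5-phosphanylidene)hexanoate | O=C(C=P(CCCC)(CCCC)CCCC)CC(=O)C(C)(C)C(=O)O[C@](C)(CCC=C(C)C)C=C | intermediate
10 | 3-hydroxy-6,6-dimethyl-5-{[(3R)-3,7-dimethylocta-1,6-dien-3-yl]oxy}cyclohexa-2,4-dien-1-one | O=C1C=C(O)C=C(O[C@](C)(CCC=C(C)C)C=C)C1(C)C | intermediate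
11 | (R)-2-methylbutanoic acid | CC[C@@H](C)C(O)=O | starting material
12 | 6,6-dimethyl-5-{[(3R)-3,7-dimethylocta-1,6-dien-3-yl]oxy}-1-oxocyclohexa-2,4-dien-3-yl (2R)-2-methylbutanoate (enol ester) | O=C1C=C(OC(=O)[C@H](C)CC)C=C(O[C@](C)(CCC=C(C)C)C=C)C1(C)C | intermediate
13 | 3-hydroxy-6,6-dimethyl-2-[(2R)-2-methylbutanoyl]-5-{[(3R)-3,7-dimethylocta-1,6-dien-3-yl]oxy}cyclohexa-2,4-dien-1-one | CC[C@@H](C)C(=O)C1=C(O)C=C(O[C@](C)(CCC=C(C)C)C=C)C(C)(C)C1=O | intermediate
14 | 3-hydroxy-4-iodo-6,6-dimethyl-2-[(2R)-2-methylbutanoyl]-5-{[(3R)-3,7-dimethylocta-1,6-dien-3-yl]oxy}cyclohexa-2,4-dien-1-one | CC[C@@H](C)C(=O)C1=C(O)C(I)=C(O[C@](C)(CCC=C(C)C)C=C)C(C)(C)C1=O | intermediate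
15 | 4-ethenyl-3-hydroxy-6,6-dimethyl-2-[(2R)-2-methylbutanoyl]-5-{[(3R)-3,7-dimethylocta-1,6-dien-3-yl]oxy}cyclohexa-2,4-dien-1-one | CC[C@@H](C)C(=O)C1=C(O)C(C=C)=C(O[C@](C)(CCC=C(C)C)C=C)C(C)(C)C1=O | intermediate
16 | (2R)-5-hydroxy-2,8,8-trimethyl-6-[(2R)-2-methylbutanoyl]-2-(4-methylpent-3-en-1-yl)-2H-chromen-7(8H)-one | CC[C@@H](C)C(=O)C1=C(O)C2=C(O[C@](C)(CCC=C(C)C)C=C2)C(C)(C)C1=O | target

**Step count and risks**

Total steps: 7. Longest linear sequence: 6 steps (1 → 4 → 10 → 13 → 14 → 15 → 16); step 2 is a one-step side branch.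

Steps most likely to fail:

1. Step 3 (proposed new method). The doubly stabilised ylide may add too slowly to the congested ester carbonyl. Acyl transfer to the ylide oxygen with loss of linalool, or a Claisen shift of the product if the temperature has to be raised, would then take over. Fallback with known chemistry, from 1 to 10: the carbocycle is taken ready-made instead of being closed. Filicinic acid (2,2-dimethylcyclohexane-1,3,5-trione) with oxalyl chloride and catalytic DMF should give 3,5-dichloro-4,4-dimethylcyclohexa-2,5-dien-1-one F1. The potassium alkoxide of 1 (KH, THF, −40 °C) replaces one vinylogous acyl chloride by addition–elimination to give 3-chloro-4,4-dimethyl-5-{[(3R)-3,7-dimethylocta-1,6-dien-3-yl]oxy}cyclohexa-2,5-dien-1-one F2. LiOH in THF–water at 0 °C hydrolyses the second vinylogous acyl chloride and returns the route at 10.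

2. Step 6. Transmetalation at the congested α-iodo vinylogous ester may be slow, so that protodeiodination or intramolecular carbopalladation of the neighbouring vinyl group competes. Fallback, from 14 to 15, brings in the two carbons as an alkyne. Sonogashira coupling with ethynyltrimethylsilane (Pd(PPh3)2Cl2, CuI, Et3N, 20 °C) gives 3-hydroxy-6,6-dimethyl-2-[(2R)-2-methylbutanoyl]-5-{[(3R)-3,7-dimethylocta-1,6-dien-3-yl]oxy}-4-[(trimethylsilyl)ethynyl]cyclohexa-2,4-dien-1-one F3. K2CO3 in MeOH gives 4-ethynyl-3-hydroxy-6,6-dimethyl-2-[(2R)-2-methylbutanoyl]-5-{[(3R)-3,7-dimethylocta-1,6-dien-3-yl]oxy}cyclohexa-2,4-dien-1-one F4. Semi-hydrogenation (H2, Pd on CaCO3 poisoned with Pb(OAc)2, quinoline) then gives 15.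

3. Step 1. Double acylation of the dichloride to the symmetrical diester, or hydrolysis of the congested acid chloride while the excess reagent is removed, would waste the chiral alcohol. Fallback, from 1 to 4, differentiates the two carbonyls stepwise. The lithium alkoxide 3 is acylated with methyl 3-chloro-2,2-dimethyl-3-oxopropanoate to give methyl (3R)-3,7-dimethylocta-1,6-dien-3-yl 2,2-dimethylpropanedioate F5. LiOH (1 equiv, THF–water) saponifies only the methyl ester to 3-{[(3R)-3,7-dimethylocta-1,6-dien-3-yl]oxy}-2,2-dimethyl-3-oxopropanoic acid F6. 1-Chloro-N,N,2-trimethylprop-1-en-1-amine then converts F6 under neutral conditions into 4.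

Further compounds
F1 | step 3 | 3,5-dichloro-4,4-dimethylcyclohexa-2,5-dien-1-one | O=C1C=C(Cl)C(C)(C)C(Cl)=C1
F2 | step 3 | 3-chloro-4,4-dimethyl-5-{[(3R)-3,7-dimethylocta-1,6-dien-3-yl]oxy}cyclohexa-2,5-dien-1-one | O=C1C=C(Cl)C(C)(C)C(O[C@](C)(CCC=C(C)C)C=C)=C1
F3 | step 6 | 3-hydroxy-6,6-dimethyl-2-[(2R)-2-methylbutanoyl]-5-{[(3R)-3,7-dimethylocta-1,6-dien-3-yl]oxy}-4-[(trimethylsilyl)ethynyl]cyclohexa-2,4-dien-1-one | CC[C@@H](C)C(=O)C1=C(O)C(C#C[Si](C)(C)C)=C(O[C@](C)(CCC=C(C)C)C=C)C(C)(C)C1=O
F4 | step 6 | 4-ethynyl-3-hydroxy-6,6-dimethyl-2-[(2R)-2-methylbutanoyl]-5-{[(3R)-3,7-dimethylocta-1,6-dien-3-yl]oxy}cyclohexa-2,4-dien-1-one | CC[C@@H](C)C(=O)C1=C(O)C(C#C)=C(O[C@](C)(CCC=C(C)C)C=C)C(C)(C)C1=O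
F5 | step 1 | methyl (3R)-3,7-dimethylocta-1,6-dien-3-yl 2,2-dimethylpropanedioate | COC(=O)C(C)(C)C(=O)O[C@](C)(CCC=C(C)C)C=C
F6 | step 1 | 3-{[(3R)-3,7-dimethylocta-1,6-dien-3-yl]oxy}-2,2-dimethyl-3-oxopropanoic acid | OC(=O)C(C)(C)C(=O)O[C@](C)(CCC=C(C)C)C=C
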